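## Analysis of the target

Isochromene numbering is used throughout: ring A is the pyran (O2, C1, C3, C4, C4a, C8a) and ring B the carbocycle (C4a, C5, C6, C7, C8, C8a).

- The target 17 is a 7,8-dihydro-6H-isochromen-6-one, an 8-deoxy azaphilone. C3 carries an (E)-3-acetoxyprop-1-enyl chain and O7 an orsellinate (2,4-dihydroxy-6-methylbenzoate).
- The chromophore is a cross-conjugated push–pull trienone: O2 donates through both C1=C8a and C3=C4 into C4a=C5–C6=O (pyrylium-enolate character). It is therefore the thermodynamic sink among its tautomers, but it is sensitive to primary amines, strong nucleophiles and light.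
- C7 is the only stereocenter and is (S). It is fully substituted (CH3, acyloxy O, the C6 carbonyl, C8H2), has no neighbouring stereocenter to relay from, and cannot epimerise, so it has to be set by absolute control.
- The feature that decides the strategy: unlike common azaphilones, C8 is a methylene. Ring B holds two sp3 carbons (C7, C8), and the C5-protonated tautomer of the chromophore is a cyclohex-3-enone whose only ring alkene is the tetrasubstituted C4a=C8a bond between the methylenes C5 and C8. That is the retron of an alkyne Diels–Alder reaction with a 2-oxydiene (C5=C6(O)–C7(CH3)=C8).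
- Sensitive groups: the primary allylic acetate (base, zerovalent palladium), the enol ether C1=C8a, and two free phenols on a hindered aryl ester.
- Difficulties: dearomatisation routes deliver C8=O or C8=C8a, not C8H2; the C7–O ester joins a tertiary α-ketol to a 2,6-disubstituted benzoic acid; and an isolated quaternary carbinol has to be made as one enantiomer.

## Retrosynthetic reasoning

**17 ⇒ 16 ⇒ 12 + 15.** The phenols of 17 are unmasked last from bis-silyl ether 16. The C7–O acyl bond of 16 is cut to tertiary alcohol 12 and aroyl chloride 15. The cut is placed late so that the electron-rich aryl unit does not pass through the oxidation that sets C7, and because 12 has only one nucleophilic site. The forward reaction has to acylate a tertiary α-ketol with a hindered acid chloride.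

**12 ⇒ 10.** The O2–C3 bond of ring A is cut. This reveals an alkyne (C3≡C4) on C4a and a formyl group (C1) on C8a of a cyclohex-3-enone, compound 10. Forward, 10 tautomerises to vinylogous acid 11 (C5 proton to O1), and the enol oxygen adds 6-endo-dig to the alkyne. The fragile chromophore thus appears late and forms downhill.

**10 ⇒ 8.** The C7–OH bond is cut. The α-hydroxy ketone C6(=O)–C7(OH)CH3 is the product of oxidising a C6=C7 silyl enol ether (via silyloxy epoxide 9). The forward step has to select one face of a tetrasubstituted enol ether with a chiral oxidant; it is the only stereo-defining step.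

**8 ⇒ 2 + 7 (key disconnection).** The bonds C5–C4a and C8–C8a are cut. Ring B falls apart into 2-silyloxydiene 2 (C5, C6, C7, C8 and the C7 methyl) and ene-diynal 7 (C1, C8a, C4a, C4, C3 and the whole side chain). This cut is chosen because it gives ring B directly at the dihydro oxidation level, with C8 and C5 as methylenes. The C6 oxygen of the diene dictates the regiochemistry, and both fragments are acyclic and of similar size. The forward reaction has to be regioselective (C5 to C4a) and site-selective for the formyl-bearing triple bond.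

**7 ⇒ 6 ⇒ 4 + 5; 4 ⇒ 3; 2 ⇒ 1.** Ynal 7 comes from propargylic alcohol 6. The C4–C4a sp–sp bond of 6 is cut to terminal alkyne 4 and bromoalkyne 5 (copper-mediated heterocoupling). Acetate 4 is made from enynol 3 and diene 2 from enone 1.

**15 ⇒ 14 ⇒ 13.** The acid chloride is made under neutral conditions from the persilylated form 14 of orsellinic acid 13.

## Alternatives that were turned down

**Alternative 1:** the textbook azaphilone route.
- Disconnection: O2–C3 and C7–O on an aromatic precursor.
- Forward key step: aldehyde A1 is cycloisomerised to a 2-benzopyrylium salt and hydroxylatively dearomatised ([Cu(MeCN)4]PF6/(−)-sparteine/O2, or a flavin monooxygenase) to the 6,8-dioxo azaphilone A2. Esterification and removal of the C8 oxygen follow.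
- Why turned down: this dearomatisation needs the resorcinol pattern, so it necessarily delivers C8=O. Deleting it means a 1,2-reduction of a vinylogous ester carbonyl next to the C6 ketone, then deoxygenation of an 8-ol that is allylic to the enol ether and β to the C7 acyloxy group. Ionisation there gives pyrylium cations, and elimination across C7–C8 aromatises ring B. At least three extra redox steps of poor chemoselectivity are added to a four- to five-step synthesis of A1.

**Alternative 2:** dearomatisation of a mono-phenol.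
- Disconnection: C7–O on phenol A3, then C8–H.
- Forward key step: hydroxylative dearomatisation of A3 at C7 to ortho-quinol A4, then conjugate reduction of the enal at C8 and cycloisomerisation.
- Why turned down: ortho-quinols without the C8 oxygen dimerise readily by [4+2] cycloaddition. Oxygen transfer must choose C7 over the free ortho position C5, and the enantioselectivity with chiral iodine reagents is not dependable. Hydride must then go only to C8 in a cross-conjugated dienone–enal–enyne. The sequence spends one oxidation and one reduction to reach a ring that a cycloaddition gives directly.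

**Alternative 3:** convergent union at C7–C8 and ring closure at C5=C4a.
- Disconnection: C7–C8 (alkylation of a lactic-acid-derived chiral enolate with a pyranylmethyl halide) and C5=C4a.
- Forward key step: intramolecular Knoevenagel-type condensation of methyl ketone A5 onto the pyranone carbonyl C4a.
- Why turned down: the pyranone carbonyl is the least electrophilic position of the ring. After O-activation, the enol can reach both C4a and C1, each closing a six-membered ring, and attack at the α-position C1 is the usual mode for such acceptors. The 2,5-disubstituted pyranone needs at least five steps, and the allylic acetate would not survive the organometallic steps that lead to A5. The route would be clearly longer.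

Key step: step 5

Remark 1: compounds 3 and 5 are taken as purchasable; 5 is otherwise one step from prop-2-yn-1-ol (N-bromosuccinimide, cat. AgNO3).

Remark 2: the sense of induction in step 6 is assigned by analogy with 1-substituted cyclohexenes (the C7 methyl in the place of the vinylic hydrogen), which calls for the L-fructose-derived ketone; should the opposite sense be found, the D-fructose-derived ketone is used with no other change.

## Route

Step 1
Reactants: 1 3-methylbut-3-en-2-one
Product: 2 triethyl[(3-methylbuta-1,3-dien-2-yl)oxy]silane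
Conditions: Et3SiOTf, Et3N, Et2O, 0 °C
Reagents that add atoms: triethylsilyl trifluoromethanesulfonate, CC[Si](CC)(CC)OS(=O)(=O)C(F)(F)F
Why: Only the acetyl methyl of 1 can enolise, so soft enolisation (silyl triflate, amine) gives the 2-silyloxydiene as a single regioisomer (silyl enol ether formation).

Step 2
Reactants: 3 (E)-pent-2-en-4-yn-1-ol
Product: 4 (E)-pent-2-en-4-yn-1-yl acetate
Conditions: Ac2O, pyridine, DMAP (cat.), CH2Cl2, 0 °C to rt
Reagents that add atoms: acetic anhydride, CC(=O)OC(C)=O
Why: DMAP-catalysed acetylation of a primary allylic alcohol; the terminal alkyne and the E alkene are not touched.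

Step 3
Reactants: 4 (E)-pent-2-en-4-yn-1-yl acetate; 5 3-bromoprop-2-yn-1-ol
Product: 6 (E)-8-hydroxyoct-2-ene-4,6-diyn-1-yl acetate
Conditions: CuCl (cat.), NH2OH·HCl, n-BuNH2 (30% aq.), CH2Cl2, 0 °C
Reagents that add atoms: none
Why: Cadiot–Chodkiewicz coupling of the copper acetylide of 4 with bromoalkyne 5 gives the unsymmetrical diyne; hydroxylamine keeps copper monovalent and suppresses homocoupling, and the acetate survives brief contact with aqueous amine at 0 °C.

Step 4
Reactants: 6 (E)-8-hydroxyoct-2-ene-4,6-diyn-1-yl acetate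
Product: 7 (E)-8-oxooct-2-ene-4,6-diyn-1-yl acetate
Conditions: Dess–Martin periodinane, CH2Cl2, 0 °C; cold filtration, used at once as a solution
Reagents that add atoms: none
Why: Dess–Martin oxidation of a propargylic alcohol under neutral, anhydrous conditions stops at the ynal and leaves the acetate and the enyne intact.

Step 5
Reactants: 2 triethyl[(3-methylbuta-1,3-dien-2-yl)oxy]silane; 7 (E)-8-oxooct-2-ene-4,6-diyn-1-yl acetate
Product: 8 (E)-5-[2-formyl-4-methyl-5-(triethylsilyloxy)cyclohexa-1,4-dien-1-yl]pent-2-en-4-yn-1-yl acetate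
Conditions: 2 (2 equiv), BHT (cat.), toluene, 45 °C, Ar; filtration through Et3N-deactivated silica
Reagents that add atoms: none
Why: Thermal, concerted [4+2] cycloaddition (Diels–Alder) of the electron-rich 2-silyloxydiene 2 with the ynal triple bond of 7; the closest known reaction type is the cycloaddition of 2-silyloxybuta-1,3-dienes with acetylenic aldehydes, ketones and esters to 1-silyloxycyclohexa-1,4-dienes. Ring B is closed in one suprafacial [4+2] event that forms C5–C4a and C8–C8a and leaves the two ring alkenes where the target needs them, C4a=C8a between the two methylenes and the enol ether C6=C7. No stereocenter is formed; the step delivers the prochiral enol ether on which step 6 sets C7. Regioselectivity is needed and is secured by the diene: the silyloxy group on C6 places the larger HOMO coefficient on C5, which bonds to the β-carbon C4a of the ynal, so that the C6 oxygen ends up 1,4 to the formyl-bearing C8a; the C7 methyl opposes this only weakly. Site selectivity is needed as well: the triple bond attached directly to the formyl group is the most electron-poor π bond of 7, while the distal triple bond and the alkene are only vinylogously activated. No Lewis acid is used, so Mukaiyama aldol addition and hetero-Diels–Alder reaction at the aldehyde are not opened and the silyl enol ether and the acetate survive. One step turns two acyclic fragments of similar size into the complete carbon skeleton of the core, with C8 already a methylene.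

Step 6
Reactants: 8 (E)-5-[2-formyl-4-methyl-5-(triethylsilyloxy)cyclohexa-1,4-dien-1-yl]pent-2-en-4-yn-1-yl acetate
Product: 10 (S,E)-5-(2-formyl-4-hydroxy-4-methyl-5-oxocyclohex-1-en-1-yl)pent-2-en-4-yn-1-yl acetate, via silyloxy epoxide 9 (not isolated)
Conditions: L-fructose-derived Shi ketone (30 mol%), KHSO5 (as Oxone, 2KHSO5·KHSO4·K2SO4), K2CO3, Bu4NHSO4, MeCN/CH2(OMe)2/aq. Na2B4O7 buffer, 0 °C; then aq. citric acid, THF, rt
Reagents that add atoms: potassium peroxymonosulfate, [K+].[O-]S(=O)(=O)OO
Why: Asymmetric Rubottom-type oxidation (Shi epoxidation of a silyl enol ether): the chiral dioxirane attacks the most electron-rich alkene C6=C7 in preference to the acceptor-substituted C4a=C8a and enyne alkenes. Epoxide 9 collapses on desilylation to the α-hydroxy ketone, the epoxide oxygen becoming the C7 hydroxyl, so the (S) configuration at C7 is set by the catalyst-controlled choice of enol ether face.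

Step 7
Reactants: 10 (S,E)-5-(2-formyl-4-hydroxy-4-methyl-5-oxocyclohex-1-en-1-yl)pent-2-en-4-yn-1-yl acetate
Product: 12 (S,E)-3-(7-hydroxy-7-methyl-6-oxo-7,8-dihydro-6H-isochromen-3-yl)prop-2-en-1-yl acetate, via hydroxymethylidene tautomer 11 (not isolated)
Conditions: CuI (10 mol%), i-Pr2NEt, CH2Cl2, rt, dark
Reagents that add atoms: none
Why: The amine moves the doubly activated C5 proton to give vinylogous acid 11, whose enol oxygen adds 6-endo-dig to the CuI-activated alkyne at C3 (the alkyne carbon that carries the alkenyl group), followed by protodemetalation; this cycloisomerisation of alkynyl vinylogous acids is the established closure of the azaphilone pyran. The product gains the pyrylium-enolate stabilisation of the chromophore, and C7 is not involved.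

Step 8
Reactants: 13 2,4-dihydroxy-6-methylbenzoic acid (orsellinic acid)
Product: 14 tert-butyldimethylsilyl 2,4-bis[(tert-butyldimethylsilyl)oxy]-6-methylbenzoate
Conditions: t-BuMe2SiCl (3.5 equiv), imidazole, DMF, rt to 40 °C
Reagents that add atoms: tert-butyldimethylsilyl chloride, CC(C)(C)[Si](C)(C)Cl
Why: Exhaustive silylation of both phenols and the acid under standard imidazole conditions; the silyl ester is the handle for the next step.

Step 9
Reactants: 14 tert-butyldimethylsilyl 2,4-bis[(tert-butyldimethylsilyl)oxy]-6-methylbenzoate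
Product: 15 2,4-bis[(tert-butyldimethylsilyl)oxy]-6-methylbenzoyl chloride
Conditions: (COCl)2, DMF (cat.), CH2Cl2, 0 °C to rt
Reagents that add atoms: oxalyl chloride, ClC(=O)C(Cl)=O
Why: Silyl esters are converted directly into acid chlorides by oxalyl chloride/DMF under neutral conditions, so the aryl silyl ethers are kept.

Step 10
Reactants: 12 (S,E)-3-(7-hydroxy-7-methyl-6-oxo-7,8-dihydro-6H-isochromen-3-yl)prop-2-en-1-yl acetate; 15 2,4-bis[(tert-butyldimethylsilyl)oxy]-6-methylbenzoyl chloride
Product: 16 (S)-3-[(E)-3-acetoxyprop-1-en-1-yl]-7-methyl-6-oxo-7,8-dihydro-6H-isochromen-7-yl 2,4-bis[(tert-butyldimethylsilyl)oxy]-6-methylbenzoate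
Conditions: DMAP (2 equiv), Et3N, CH2Cl2, 0 °C to 40 °C
Reagents that add atoms: none
Why: DMAP-mediated acylation of the tertiary O7 hydroxyl, the only nucleophilic site of 12, by the electron-rich aroyl chloride through its acylpyridinium salt; acylation of azaphilone C7 alcohols with acid chlorides and tertiary amines is the usual way to such esters. The C–O bond at C7 is not broken, so the configuration is kept.

Step 11
Reactants: 16 (S)-3-[(E)-3-acetoxyprop-1-en-1-yl]-7-methyl-6-oxo-7,8-dihydro-6H-isochromen-7-yl 2,4-bis[(tert-butyldimethylsilyl)oxy]-6-methylbenzoate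
Product: 17 (S)-3-[(E)-3-acetoxyprop-1-en-1-yl]-7-methyl-6-oxo-7,8-dihydro-6H-isochromen-7-yl 2,4-dihydroxy-6-methylbenzoate (target)
Conditions: HF·pyridine, pyridine, THF, 0 °C
Reagents that add atoms: none
Why: Aryl silyl ethers are cleaved by buffered fluoride under conditions that leave the allylic acetate, the aryl ester and the pyran chromophore untouched (fluoride desilylation).

## Compound list

1 | 3-methylbut-3-en-2-one | CC(=O)C(C)=C | starting material
2 | triethyl[(3-methylbuta-1,3-dien-2-yl)oxy]silane | C=C(C)C(=C)O[Si](CC)(CC)CC | intermediate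
3 | (E)-pent-2-en-4-yn-1-ol | OC/C=C/C#C | starting material
4 | (E)-pent-2-en-4-yn-1-yl acetate | CC(=O)OC/C=C/C#C | intermediate
5 | 3-bromoprop-2-yn-1-ol | OCC#CBr | starting material
6 | (E)-8-hydroxyoct-2-ene-4,6-diyn-1-yl acetate | CC(=O)OC/C=C/C#CC#CCO | intermediate
7 | (E)-8-oxooct-2-ene-4,6-diyn-1-yl acetate | CC(=O)OC/C=C/C#CC#CC=O | intermediate
8 | (E)-5-[2-formyl-4-methyl-5-(triethylsilyloxy)cyclohexa-1,4-dien-1-yl]pent-2-en-4-yn-1-yl acetate | CC(=O)OC/C=C/C#CC1=C(C=O)CC(C)=C(O[Si](CC)(CC)CC)C1 | intermediate
9 | (E)-5-[(1S,6S)-4-formyl-6-methyl-1-(triethylsilyloxy)-7-oxabicyclo[4.1.0]hept-3-en-3-yl]pent-2-en-4-yn-1-yl acetate | CC(=O)OC/C=C/C#CC1=C(C=O)C[C@]2(C)O[C@]2(O[Si](CC)(CC)CC)C1 | intermediate (not isolated)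
10 | (S,E)-5-(2-formyl-4-hydroxy-4-methyl-5-oxocyclohex-1-en-1-yl)pent-2-en-4-yn-1-yl acetate | CC(=O)OC/C=C/C#CC1=C(C=O)C[C@](C)(O)C(=O)C1 | intermediate
11 | (E)-5-[(4S,6Z)-4-hydroxy-6-(hydroxymethylidene)-4-methyl-3-oxocyclohex-1-en-1-yl]pent-2-en-4-yn-1-yl acetate | CC(=O)OC/C=C/C#CC1=CC(=O)[C@@](C)(O)C/C1=C/O | intermediate (not isolated)
12 | (S,E)-3-(7-hydroxy-7-methyl-6-oxo-7,8-dihydro-6H-isochromen-3-yl)prop-2-en-1-yl acetate | CC(=O)OC/C=C/C1=CC2=CC(=O)[C@@](C)(O)CC2=CO1 | intermediate
13 | 2,4-dihydroxy-6-methylbenzoic acid | Cc1cc(O)cc(O)c1C(=O)O | starting material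
14 | tert-butyldimethylsilyl 2,4-bis[(tert-butyldimethylsilyl)oxy]-6-methylbenzoate | Cc1cc(O[Si](C)(C)C(C)(C)C)cc(O[Si](C)(C)C(C)(C)C)c1C(=O)O[Si](C)(C)C(C)(C)C | intermediate
15 | 2,4-bis[(tert-butyldimethylsilyl)oxy]-6-methylbenzoyl chloride | Cc1cc(O[Si](C)(C)C(C)(C)C)cc(O[Si](C)(C)C(C)(C)C)c1C(Cl)=O | intermediate
16 | (S)-3-[(E)-3-acetoxyprop-1-en-1-yl]-7-methyl-6-oxo-7,8-dihydro-6H-isochromen-7-yl 2,4-bis[(tert-butyldimethylsilyl)oxy]-6-methylbenzoate | CC(=O)OC/C=C/C1=CC2=CC(=O)[C@@](C)(OC(=O)c3c(C)cc(O[Si](C)(C)C(C)(C)C)cc3O[Si](C)(C)C(C)(C)C)CC2=CO1 | intermediate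
17 | (S)-3-[(E)-3-acetoxyprop-1-en-1-yl]-7-methyl-6-oxo-7,8-dihydro-6H-isochromen-7-yl 2,4-dihydroxy-6-methylbenzoate | CC(=O)OC/C=C/C1=CC2=CC(=O)[C@@](C)(OC(=O)c3c(C)cc(O)cc3O)CC2=CO1 | target

## Step count and least certain steps

Total: 11 steps. Longest linear sequence: 8 steps (3 → 4 → 6 → 7 → 8 → 10 → 12 → 16 → 17; steps 2, 3, 4, 5, 6, 7, 10, 11).

**Step 5 (key step).**
- What may go wrong: thermal oligomerisation of the ene-diynal before it is trapped by the diene; erosion of regioselectivity, because the C7 methyl directs against the silyloxy group; air oxidation of the 1,4-diene to the arene during handling.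
- Fallback: it sets out from 2 and comes back to the route at 10. The cycloaddition would be run with a storable, silyl-capped ynal, and the side chain attached afterwards.
  - 5-(Trimethylsilyl)penta-2,4-diynal F1 would be made from commercial 1,4-bis(trimethylsilyl)buta-1,3-diyne (MeLi·LiBr, then DMF).
  - Heated with 2 as in step 5, it should give 5-methyl-4-(triethylsilyloxy)-2-[(trimethylsilyl)ethynyl]cyclohexa-1,4-diene-1-carbaldehyde F2.
  - Epoxidation as in step 6 should give (S)-5-hydroxy-5-methyl-4-oxo-2-[(trimethylsilyl)ethynyl]cyclohex-1-ene-1-carbaldehyde F3.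
  - Buffered fluoride (Bu4NF/AcOH, THF, 0 °C) should free the alkyne to (S)-2-ethynyl-5-hydroxy-5-methyl-4-oxocyclohex-1-ene-1-carbaldehyde F4.
  - Sonogashira coupling (Pd(PPh3)2Cl2, CuI, Et3N) with (E)-3-iodoprop-2-en-1-yl acetate F5 (from commercial (E)-3-iodoprop-2-en-1-ol and Ac2O) should give 10. Any 10 that cyclises under these conditions is simply 12.

**Step 6.**
- What may go wrong: insufficient or reversed facial selectivity on a tetrasubstituted cyclic enol ether whose two faces differ only through silyloxy versus methyl; oxidation of the aldehyde by the peroxide; base-induced tautomerisation and loss of material to the aqueous phase.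
- Fallback: it sets out from 1, 7 and 15 and comes back to the route at 16. The C7–O bond would be made by acyl migration in an isolable enol ester epoxide, and steps 6, 7 and 10 are replaced.
  - The potassium enolate of 1 (KN(SiMe3)2, THF, −78 °C) would be O-acylated with 15 to 3-methylbuta-1,3-dien-2-yl 2,4-bis[(tert-butyldimethylsilyl)oxy]-6-methylbenzoate F6.
  - Cycloaddition with 7 (toluene, 80 °C) should give 5-[(E)-5-acetoxypent-3-en-1-yn-1-yl]-4-formyl-2-methylcyclohexa-1,4-dien-1-yl 2,4-bis[(tert-butyldimethylsilyl)oxy]-6-methylbenzoate F7.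
  - Epoxidation with the chiral ketone and KHSO5 should give (1S,6S)-3-[(E)-5-acetoxypent-3-en-1-yn-1-yl]-4-formyl-6-methyl-7-oxabicyclo[4.1.0]hept-3-en-1-yl 2,4-bis[(tert-butyldimethylsilyl)oxy]-6-methylbenzoate F8. Enol ester epoxides can be isolated and enriched by crystallisation.
  - Acid-catalysed rearrangement (TsOH, acyl transfer to the epoxide oxygen with retention at C7) should give (S)-4-[(E)-5-acetoxypent-3-en-1-yn-1-yl]-3-formyl-1-methyl-6-oxocyclohex-3-en-1-yl 2,4-bis[(tert-butyldimethylsilyl)oxy]-6-methylbenzoate F9. The mirror-image epoxide would be funnelled to the same F9 by the thermal acyloxy shift, which proceeds with inversion.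
  - Cycloisomerisation as in step 7 then gives 16.

**Step 10.**
- What may go wrong: acylation of the tertiary α-ketol by the doubly ortho-substituted aroyl chloride may be so slow that decomposition of the chromophore by the amine bases or hydrolysis of the acid chloride wins.
- Fallback: it sets out from 12 and 13 and comes back to the route at 17. The acyl donor is changed from an acid chloride to a ring-strained salicylate acetonide that is opened by the alkoxide.
  - 13 with acetone, (CF3CO)2O and CF3CO2H should give 7-hydroxy-2,2,5-trimethyl-4H-1,3-benzodioxin-4-one F10.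
  - Silylation (t-BuMe2SiCl, imidazole) gives 7-[(tert-butyldimethylsilyl)oxy]-2,2,5-trimethyl-4H-1,3-benzodioxin-4-one F11.
  - The sodium alkoxide of 12 (NaN(SiMe3)2, THF, −78 °C) should open F11 with loss of acetone to (S)-3-[(E)-3-acetoxyprop-1-en-1-yl]-7-methyl-6-oxo-7,8-dihydro-6H-isochromen-7-yl 4-[(tert-butyldimethylsilyl)oxy]-2-hydroxy-6-methylbenzoate F12.
  - Desilylation as in step 11 gives 17.

## Further compounds

F1 | step 5 | 5-(trimethylsilyl)penta-2,4-diynal | C[Si](C)(C)C#CC#CC=O
F2 | step 5 | 5-methyl-4-(triethylsilyloxy)-2-[(trimethylsilyl)ethynyl]cyclohexa-1,4-diene-1-carbaldehyde | C[Si](C)(C)C#CC1=C(C=O)CC(C)=C(O[Si](CC)(CC)CC)C1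
F3 | step 5 | (S)-5-hydroxy-5-methyl-4-oxo-2-[(trimethylsilyl)ethynyl]cyclohex-1-ene-1-carbaldehyde | C[Si](C)(C)C#CC1=C(C=O)C[C@](C)(O)C(=O)C1
F4 | step 5 | (S)-2-ethynyl-5-hydroxy-5-methyl-4-oxocyclohex-1-ene-1-carbaldehyde | C#CC1=C(C=O)C[C@](C)(O)C(=O)C1
F5 | step 5 | (E)-3-iodoprop-2-en-1-yl acetate | CC(=O)OC/C=C/I
F6 | step 6 | 3-methylbuta-1,3-dien-2-yl 2,4-bis[(tert-butyldimethylsilyl)oxy]-6-methylbenzoate | C=C(C)C(=C)OC(=O)c1c(C)cc(O[Si](C)(C)C(C)(C)C)cc1O[Si](C)(C)C(C)(C)C
F7 | step 6 | 5-[(E)-5-acetoxypent-3-en-1-yn-1-yl]-4-formyl-2-methylcyclohexa-1,4-dien-1-yl 2,4-bis[(tert-butyldimethylsilyl)oxy]-6-methylbenzoate | CC(=O)OC/C=C/C#CC1=C(C=O)CC(C)=C(OC(=O)c2c(C)cc(O[Si](C)(C)C(C)(C)C)cc2O[Si](C)(C)C(C)(C)C)C1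
F8 | step 6 | (1S,6S)-3-[(E)-5-acetoxypent-3-en-1-yn-1-yl]-4-formyl-6-methyl-7-oxabicyclo[4.1.0]hept-3-en-1-yl 2,4-bis[(tert-butyldimethylsilyl)oxy]-6-methylbenzoate | CC(=O)OC/C=C/C#CC1=C(C=O)C[C@]2(C)O[C@]2(OC(=O)c3c(C)cc(O[Si](C)(C)C(C)(C)C)cc3O[Si](C)(C)C(C)(C)C)C1
F9 | step 6 | (S)-4-[(E)-5-acetoxypent-3-en-1-yn-1-yl]-3-formyl-1-methyl-6-oxocyclohex-3-en-1-yl 2,4-bis[(tert-butyldimethylsilyl)oxy]-6-methylbenzoate | CC(=O)OC/C=C/C#CC1=C(C=O)C[C@](C)(OC(=O)c2c(C)cc(O[Si](C)(C)C(C)(C)C)cc2O[Si](C)(C)C(C)(C)C)C(=O)C1
F10 | step 10 | 7-hydroxy-2,2,5-trimethyl-4H-1,3-benzodioxin-4-one | Cc1cc(O)cc2OC(C)(C)OC(=O)c12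
F11 | step 10 | 7-[(tert-butyldimethylsilyl)oxy]-2,2,5-trimethyl-4H-1,3-benzodioxin-4-one | Cc1cc(O[Si](C)(C)C(C)(C)C)cc2OC(C)(C)OC(=O)c12
F12 | step 10 | (S)-3-[(E)-3-acetoxyprop-1-en-1-yl]-7-methyl-6-oxo-7,8-dihydro-6H-isochromen-7-yl 4-[(tert-butyldimethylsilyl)oxy]-2-hydroxy-6-methylbenzoate | CC(=O)OC/C=C/C1=CC2=CC(=O)[C@@](C)(OC(=O)c3c(C)cc(O[Si](C)(C)C(C)(C)C)cc3O)CC2=CO1
A1 | alternative 1 | (E)-5-(2-formyl-3,5-dihydroxy-4-methylphenyl)pent-2-en-4-yn-1-yl acetate | CC(=O)OC/C=C/C#Cc1cc(O)c(C)c(O)c1C=O
A2 | alternative 1 | (R,E)-3-(7-hydroxy-7-methyl-6,8-dioxo-7,8-dihydro-6H-isochromen-3-yl)prop-2-en-1-yl acetate (same spatial arrangement at C7 as the target) | CC(=O)OC/C=C/C1=CC2=CC(=O)[C@@](C)(O)C(=O)C2=CO1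
A3 | alternative 2 | (E)-5-(2-formyl-5-hydroxy-4-methylphenyl)pent-2-en-4-yn-1-yl acetate | CC(=O)OC/C=C/C#Cc1cc(O)c(C)cc1C=O
A4 | alternative 2 | (S,E)-5-(6-formyl-4-hydroxy-4-methyl-3-oxocyclohexa-1,5-dien-1-yl)pent-2-en-4-yn-1-yl acetate | CC(=O)OC/C=C/C#CC1=CC(=O)[C@@](C)(O)C=C1C=O
A5 | alternative 3 | (E)-3-{5-[(S)-2-hydroxy-2-methyl-3-oxobutyl]-4-oxo-4H-pyran-2-yl}prop-2-en-1-yl acetate | CC(=O)OC/C=C/C1=CC(=O)C(C[C@](C)(O)C(C)=O)=CO1
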